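**Retrosynthetic overview**
1. Target 22 ⇒ diol 18 by removing the two esters; the C2–O bond of 18 ⇒ cyclopentene 16 by a hydroxyl-guided copper hydride hydro-oxygenation (key C–O bond, new reaction).
2. Seven-membered ring ⇒ ring-closing metathesis of triene 13 (C8=C9); C4 carbinol ⇒ isopropyl Grignard addition to enone 11.
3. Enone 11 ⇒ aldol 9 by loss of the C2 silanol (the silyloxy group is a traceless stereo-relay); 9 ⇒ enone 4 + MeMgBr + 3-methylbut-3-enal (conjugate addition then aldol).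
4. Enone 4 ⇒ commercial (S)-4-silyloxycyclopentenone 1 + allylmagnesium bromide.
5. Ring order: the five-membered ring is bought with 1; the seven-membered ring is closed in step 6.

Assumption: the (Z)-2-methylbut-2-enoate of the SMILES is the angelate, and the ring stereocentres are (1R,3R,3aS,4S,8aR) in azulene numbering.

Numbering used in the text (daucane): C1 quaternary ring-fusion carbon with CH3, C2 angelate carbon, C3 CH2, C4 carbinol carbon with isopropyl, C5 ring-fusion CH, C6 aroyloxy carbon, C7 CH2, C8 methyl-bearing alkene carbon, C9 alkene CH, C10 CH2.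

The stereochemical rationales below are reasoned from models and analogy; none has been tested on these substrates.

**Step 1**
Reactants: 1 (4S)-4-[(tert-butyldimethylsilyl)oxy]cyclopent-2-en-1-one; 2 allylmagnesium bromide
Product: 4 (4S)-4-[(tert-butyldimethylsilyl)oxy]-3-(prop-2-en-1-yl)cyclopent-2-en-1-one, via trimethylsilyl enol ether 3 (not isolated)
Conditions: 2, CuBr·SMe2 (5 mol %), TMSCl, THF, –78 °C; then Pd(OAc)2 (10 mol %), O2, DMSO, 23 °C
Reagents that add atoms: allylmagnesium bromide 2, C=CC[Mg]Br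
Why: Copper-catalysed conjugate allylation in the presence of TMSCl occurs anti to the OTBS group and leaves silyl enol ether 3, which Saegusa–Ito oxidation returns to the enone with the allyl group on the β-carbon; the silyloxy stereocentre is untouched.

**Step 2**
Reactants: 5 3-methylbut-3-en-1-ol
Product: 6 3-methylbut-3-enal
Conditions: Dess–Martin periodinane, pyridine, CH2Cl2, 0 °C; used at once as a cold CH2Cl2 solution
Reagents that add atoms: none
Why: Buffered Dess–Martin oxidation gives the β,γ-unsaturated aldehyde without moving the double bond into conjugation; no stereocentre is formed.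

**Step 3**
Reactants: 4 (4S)-4-[(tert-butyldimethylsilyl)oxy]-3-(prop-2-en-1-yl)cyclopent-2-en-1-one; 7 methylmagnesium bromide; 6 3-methylbut-3-enal
Product: 9 (2S,3R,4S)-4-[(tert-butyldimethylsilyl)oxy]-2-[(1S)-1-hydroxy-3-methylbut-3-en-1-yl]-3-methyl-3-(prop-2-en-1-yl)cyclopentan-1-one, via bromomagnesium enolate 8 (not isolated)
Conditions: 7 (1.1 equiv), CuBr·SMe2 (10 mol %), THF–Me2S, –40 °C; then 6 (2 equiv), –78 °C
Reagents that add atoms: methylmagnesium bromide 7, C[Mg]Br; 3-methylbut-3-enal 6, CC(=C)CC=O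
Why: Copper-catalysed conjugate methylation occurs anti to OTBS (C1: methyl trans, allyl cis to OTBS), and the ring-locked (E)-enolate 8 then adds to 6 through a closed Zimmerman–Traxler transition state on the face away from OTBS and the pseudo-axial allyl group, which sets C5 (side chain cis to methyl, trans to allyl) and the anti aldol centre C6.

**Step 4**
Reactants: 9 (2S,3R,4S)-4-[(tert-butyldimethylsilyl)oxy]-2-[(1S)-1-hydroxy-3-methylbut-3-en-1-yl]-3-methyl-3-(prop-2-en-1-yl)cyclopentan-1-one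
Product: 11 (4S,5S)-5-[(1S)-1-hydroxy-3-methylbut-3-en-1-yl]-4-methyl-4-(prop-2-en-1-yl)cyclopent-2-en-1-one, via desilylated β-hydroxy ketone 10 (not isolated)
Conditions: AcOH–THF–H2O (3:1:1), 60 °C
Reagents that add atoms: none
Why: Aqueous acetic acid cleaves the secondary TBS ether and the β-hydroxy cyclopentanone 10 then loses water by acid-catalysed β-elimination through the less hindered C3 enol (the dehydration known for β-hydroxy cyclopentanones), which erases the C2 relay centre after it has set C1, C5 and C6 and leaves the more hindered aldol hydroxyl in place.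

**Step 5**
Reactants: 11 (4S,5S)-5-[(1S)-1-hydroxy-3-methylbut-3-en-1-yl]-4-methyl-4-(prop-2-en-1-yl)cyclopent-2-en-1-one; 12 isopropylmagnesium chloride
Product: 13 (1S,4S,5S)-5-[(1S)-1-hydroxy-3-methylbut-3-en-1-yl]-4-methyl-1-(propan-2-yl)-4-(prop-2-en-1-yl)cyclopent-2-en-1-ol
Conditions: 12 (2.5 equiv), LaCl3·2LiCl (1 equiv), THF, –20 °C
Reagents that add atoms: isopropylmagnesium chloride 12, CC(C)[Mg]Cl
Why: LaCl3·2LiCl-promoted Grignard 1,2-addition (enolisation and conjugate addition suppressed) reaches the enone carbonyl from the face anti to the C5 side chain, so the tertiary C4–OH ends up cis to the side chain and the C1 methyl group.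

**Step 6**
Reactants: 13 (1S,4S,5S)-5-[(1S)-1-hydroxy-3-methylbut-3-en-1-yl]-4-methyl-1-(propan-2-yl)-4-(prop-2-en-1-yl)cyclopent-2-en-1-ol
Product: 14 (3S,3aS,4S,8aS)-6,8a-dimethyl-3-(propan-2-yl)-3,3a,4,5,8,8a-hexahydroazulene-3,4-diol
Conditions: second-generation Grubbs catalyst RuCl2(=CHPh)(PCy3)(H2IMes) (5 mol %), CH2Cl2, 40 °C
Reagents that add atoms: none
Why: Ring-closing metathesis of the allyl and 2-methylallyl groups closes the trans-fused seven-membered ring with the trisubstituted C8=C9 bond and releases ethene; the cyclopentene, flanked by two fully substituted carbons, stays out of the reaction and no stereocentre changes.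

**Step 7**
Reactants: 14 (3S,3aS,4S,8aS)-6,8a-dimethyl-3-(propan-2-yl)-3,3a,4,5,8,8a-hexahydroazulene-3,4-diol; 15 4-[(tert-butyldimethylsilyl)oxy]benzoic acid
Product: 16 (3S,3aS,4S,8aS)-3-hydroxy-6,8a-dimethyl-3-(propan-2-yl)-3,3a,4,5,8,8a-hexahydroazulen-4-yl 4-[(tert-butyldimethylsilyl)oxy]benzoate
Conditions: 15, DCC, DMAP (0.2 equiv), CH2Cl2, 23 °C
Reagents that add atoms: 4-[(tert-butyldimethylsilyl)oxy]benzoic acid 15, CC(C)(C)[Si](C)(C)Oc1ccc(cc1)C(O)=O
Why: Steglich esterification acylates the only secondary hydroxyl (C6) while the tertiary allylic C4–OH does not react; no stereocentre changes.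

**Step 8**
Reactants: 16 (3S,3aS,4S,8aS)-3-hydroxy-6,8a-dimethyl-3-(propan-2-yl)-3,3a,4,5,8,8a-hexahydroazulen-4-yl 4-[(tert-butyldimethylsilyl)oxy]benzoate
Product: 18 (1R,3R,3aS,4S,8aR)-1,3-dihydroxy-6,8a-dimethyl-3-(propan-2-yl)-1,2,3,3a,4,5,8,8a-octahydroazulen-4-yl 4-[(tert-butyldimethylsilyl)oxy]benzoate, via bis-silyl ether 17 (not isolated)
Conditions: Cu(OAc)2 (5 mol %), DTBM-SEGPHOS (6 mol %, matched enantiomer), (MeO)2MeSiH (3 equiv), Me3SiOOSiMe3 (1.5 equiv, slow addition), THF, 40 °C; then MeOH, AcOH (cat.), 23 °C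
Reagents that add atoms: bis(trimethylsilyl) peroxide, C[Si](C)(C)OO[Si](C)(C)C
Why: Proposed new method: copper hydride-catalysed hydro-oxygenation of an unprotected allylic alcohol – the silane silylates the C4–OH in situ, the phosphine-ligated copper hydride adds across C2=C3 with copper at C2, the carbon distal to the C–O bond (inductive regiocontrol), from the less hindered face that carries the C4 oxygen and the C1 methyl group (the other face is shielded by the isopropyl group and C10), and the secondary alkylcopper is oxidised with retention by the O–O bond of the silyl peroxide while the silane turns Cu–OSiMe3 back into Cu–H, so C2–O forms cis to C4–OH; the closest known reactions are the copper hydride-catalysed hydroamination of unprotected allylic alcohols to γ-amino alcohols with O-benzoylhydroxylamines (the C–N counterpart) and the electrophilic hydroxylation of organometallic reagents with bis(trimethylsilyl) peroxide.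

**Step 9**
Reactants: 18 (1R,3R,3aS,4S,8aR)-1,3-dihydroxy-6,8a-dimethyl-3-(propan-2-yl)-1,2,3,3a,4,5,8,8a-octahydroazulen-4-yl 4-[(tert-butyldimethylsilyl)oxy]benzoate; 19 angelic acid
Product: 21 (1R,3R,3aS,4S,8aR)-3-hydroxy-6,8a-dimethyl-1-{[(2Z)-2-methylbut-2-enoyl]oxy}-3-(propan-2-yl)-1,2,3,3a,4,5,8,8a-octahydroazulen-4-yl 4-[(tert-butyldimethylsilyl)oxy]benzoate, via angelic 2,4,6-trichlorobenzoic anhydride 20 (not isolated)
Conditions: 19, 2,4,6-trichlorobenzoyl chloride, Et3N, toluene, 23 °C; then 18, 80 °C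
Reagents that add atoms: angelic acid 19, C/C=C(/C)C(O)=O
Why: Yamaguchi-type acylation with the preformed mixed anhydride, run without a nucleophilic catalyst so the (Z)-double bond does not isomerise to the tiglate, esterifies the secondary C2–OH while the tertiary C4–OH stays free; no stereocentre changes.

**Step 10**
Reactants: 21 (1R,3R,3aS,4S,8aR)-3-hydroxy-6,8a-dimethyl-1-{[(2Z)-2-methylbut-2-enoyl]oxy}-3-(propan-2-yl)-1,2,3,3a,4,5,8,8a-octahydroazulen-4-yl 4-[(tert-butyldimethylsilyl)oxy]benzoate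
Product: 22 (1R,3R,3aS,4S,8aR)-3-hydroxy-6,8a-dimethyl-1-{[(2Z)-2-methylbut-2-enoyl]oxy}-3-(propan-2-yl)-1,2,3,3a,4,5,8,8a-octahydroazulen-4-yl 4-hydroxybenzoate
Conditions: KHF2, MeOH, 23 °C
Reagents that add atoms: none
Why: KHF2 in methanol cleaves phenolic silyl ethers selectively under near-neutral conditions, so both esters and the angelate geometry survive; no stereocentre changes.

**Compound list**
1 | (4S)-4-[(tert-butyldimethylsilyl)oxy]cyclopent-2-en-1-one | CC(C)(C)[Si](C)(C)O[C@H]1CC(=O)C=C1 | starting material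
2 | allylmagnesium bromide | C=CC[Mg]Br | starting material
3 | tert-butyl(dimethyl){[(1S,2S)-2-(prop-2-en-1-yl)-4-[(trimethylsilyl)oxy]cyclopent-3-en-1-yl]oxy}silane (allyl trans to OTBS) | CC(C)(C)[Si](C)(C)O[C@H]1CC(O[Si](C)(C)C)=C[C@@H]1CC=C | intermediate
4 | (4S)-4-[(tert-butyldimethylsilyl)oxy]-3-(prop-2-en-1-yl)cyclopent-2-en-1-one | CC(C)(C)[Si](C)(C)O[C@H]1CC(=O)C=C1CC=C | intermediate
5 | 3-methylbut-3-en-1-ol | CC(=C)CCO | starting material
6 | 3-methylbut-3-enal | CC(=C)CC=O | intermediate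
7 | methylmagnesium bromide | C[Mg]Br | starting material
8 | bromomagnesium (3R,4S)-4-[(tert-butyldimethylsilyl)oxy]-3-methyl-3-(prop-2-en-1-yl)cyclopent-1-en-1-olate | CC(C)(C)[Si](C)(C)O[C@H]1CC(O[Mg]Br)=C[C@@]1(C)CC=C | intermediate
9 | (2S,3R,4S)-4-[(tert-butyldimethylsilyl)oxy]-2-[(1S)-1-hydroxy-3-methylbut-3-en-1-yl]-3-methyl-3-(prop-2-en-1-yl)cyclopentan-1-one | CC(C)(C)[Si](C)(C)O[C@H]1CC(=O)[C@H]([C@@H](O)CC(C)=C)[C@@]1(C)CC=C | intermediate
10 | (2S,3R,4S)-4-hydroxy-2-[(1S)-1-hydroxy-3-methylbut-3-en-1-yl]-3-methyl-3-(prop-2-en-1-yl)cyclopentan-1-one | O[C@H]1CC(=O)[C@H]([C@@H](O)CC(C)=C)[C@@]1(C)CC=C | intermediate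
11 | (4S,5S)-5-[(1S)-1-hydroxy-3-methylbut-3-en-1-yl]-4-methyl-4-(prop-2-en-1-yl)cyclopent-2-en-1-one | C1=CC(=O)[C@H]([C@@H](O)CC(C)=C)[C@@]1(C)CC=C | intermediate
12 | isopropylmagnesium chloride | CC(C)[Mg]Cl | starting material
13 | (1S,4S,5S)-5-[(1S)-1-hydroxy-3-methylbut-3-en-1-yl]-4-methyl-1-(propan-2-yl)-4-(prop-2-en-1-yl)cyclopent-2-en-1-ol | C1=C[C@@](O)(C(C)C)[C@H]([C@@H](O)CC(C)=C)[C@@]1(C)CC=C | intermediate
14 | (3S,3aS,4S,8aS)-6,8a-dimethyl-3-(propan-2-yl)-3,3a,4,5,8,8a-hexahydroazulene-3,4-diol | C1=C[C@@](O)(C(C)C)[C@@H]2[C@@H](O)CC(C)=CC[C@]21C | intermediate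
15 | 4-[(tert-butyldimethylsilyl)oxy]benzoic acid | CC(C)(C)[Si](C)(C)Oc1ccc(cc1)C(O)=O | starting material
16 | (3S,3aS,4S,8aS)-3-hydroxy-6,8a-dimethyl-3-(propan-2-yl)-3,3a,4,5,8,8a-hexahydroazulen-4-yl 4-[(tert-butyldimethylsilyl)oxy]benzoate | C1=C[C@@](O)(C(C)C)[C@@H]2[C@@H](OC(=O)c3ccc(O[Si](C)(C)C(C)(C)C)cc3)CC(C)=CC[C@]21C | intermediate
17 | (1R,3R,3aS,4S,8aR)-3-{[dimethoxy(methyl)silyl]oxy}-6,8a-dimethyl-3-(propan-2-yl)-1-[(trimethylsilyl)oxy]-1,2,3,3a,4,5,8,8a-octahydroazulen-4-yl 4-[(tert-butyldimethylsilyl)oxy]benzoate | C[Si](C)(C)O[C@@H]1C[C@@](O[Si](C)(OC)OC)(C(C)C)[C@@H]2[C@@H](OC(=O)c3ccc(O[Si](C)(C)C(C)(C)C)cc3)CC(C)=CC[C@]21C | intermediate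
18 | (1R,3R,3aS,4S,8aR)-1,3-dihydroxy-6,8a-dimethyl-3-(propan-2-yl)-1,2,3,3a,4,5,8,8a-octahydroazulen-4-yl 4-[(tert-butyldimethylsilyl)oxy]benzoate | O[C@@H]1C[C@@](O)(C(C)C)[C@@H]2[C@@H](OC(=O)c3ccc(O[Si](C)(C)C(C)(C)C)cc3)CC(C)=CC[C@]21C | intermediate
19 | angelic acid, (2Z)-2-methylbut-2-enoic acid | C/C=C(/C)C(O)=O | starting material
20 | (2Z)-2-methylbut-2-enoic 2,4,6-trichlorobenzoic anhydride | C/C=C(/C)C(=O)OC(=O)c1c(Cl)cc(Cl)cc1Cl | intermediate
21 | (1R,3R,3aS,4S,8aR)-3-hydroxy-6,8a-dimethyl-1-{[(2Z)-2-methylbut-2-enoyl]oxy}-3-(propan-2-yl)-1,2,3,3a,4,5,8,8a-octahydroazulen-4-yl 4-[(tert-butyldimethylsilyl)oxy]benzoate | C/C=C(/C)C(=O)O[C@@H]1C[C@@](O)(C(C)C)[C@@H]2[C@@H](OC(=O)c3ccc(O[Si](C)(C)C(C)(C)C)cc3)CC(C)=CC[C@]21C | intermediate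
22 | (1R,3R,3aS,4S,8aR)-3-hydroxy-6,8a-dimethyl-1-{[(2Z)-2-methylbut-2-enoyl]oxy}-3-(propan-2-yl)-1,2,3,3a,4,5,8,8a-octahydroazulen-4-yl 4-hydroxybenzoate | C/C=C(/C)C(=O)O[C@@H]1C[C@@](O)(C(C)C)[C@@H]2[C@@H](OC(=O)c3ccc(O)cc3)CC(C)=CC[C@]21C | target

**Step count**
Total: 10 steps. Longest linear sequence: 9 steps (steps 1, 3, 4, 5, 6, 7, 8, 9, 10, from 1); step 2 is a one-step side branch.

Stereocentres: C1, C5 and C6 are set in step 3 (relayed from the silyloxy centre of 1), C4 in step 5, C2 in step 8.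

**Three steps most likely to fail**

Step 3 (three stereocentres in one flask; the anti:syn ratio at C6 is the weakest point, and the acidic aldehyde 6 can quench the enolate).

Step 4 (the acid could also dehydrate the aldol hydroxyl or cause retro-aldol cleavage). The fallback replaces the acid route by a base-induced β-elimination on a protected aldol. From 9, TESOTf and 2,6-lutidine give (2S,3R,4S)-4-[(tert-butyldimethylsilyl)oxy]-3-methyl-2-{(1S)-3-methyl-1-[(triethylsilyl)oxy]but-3-en-1-yl}-3-(prop-2-en-1-yl)cyclopentan-1-one F1. DBU in CH2Cl2 then removes the ring silyloxy group through the kinetically favoured C3 enolate, giving (4S,5S)-4-methyl-5-{(1S)-3-methyl-1-[(triethylsilyl)oxy]but-3-en-1-yl}-4-(prop-2-en-1-yl)cyclopent-2-en-1-one F2. HF·pyridine in THF removes the triethylsilyl group. This fallback sets out from 9 and returns to the route at 11.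

Step 8 (the proposed new reaction; the cis-alkene lies between two fully substituted carbons, the peroxide may oxidise the phosphine or be reduced directly by the copper hydride, and the face selectivity is untested). The fallback uses known chemistry. From 16, hydroxyl-directed epoxidation with VO(acac)2 (cat.) and t-BuOOH in CH2Cl2 gives (1S,2S,3R,3aS,4S,8aR)-1,2-epoxy-3-hydroxy-6,8a-dimethyl-3-(propan-2-yl)-1,2,3,3a,4,5,8,8a-octahydroazulen-4-yl 4-[(tert-butyldimethylsilyl)oxy]benzoate F3, with the epoxide oxygen cis to the tertiary hydroxyl. The trivalent titanium reagent Cp2TiCl (from Cp2TiCl2 and Zn) with 1,4-cyclohexadiene in THF then opens the epoxide at C3, the carbon next to the carbinol, and leaves the C2–O bond in place; the aryl ester is not touched. This fallback sets out from 16 and returns to the route at 18.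

**Further compounds**
F1 | step 4 | (2S,3R,4S)-4-[(tert-butyldimethylsilyl)oxy]-3-methyl-2-{(1S)-3-methyl-1-[(triethylsilyl)oxy]but-3-en-1-yl}-3-(prop-2-en-1-yl)cyclopentan-1-one | CC(C)(C)[Si](C)(C)O[C@H]1CC(=O)[C@H]([C@@H](O[Si](CC)(CC)CC)CC(C)=C)[C@@]1(C)CC=C
F2 | step 4 | (4S,5S)-4-methyl-5-{(1S)-3-methyl-1-[(triethylsilyl)oxy]but-3-en-1-yl}-4-(prop-2-en-1-yl)cyclopent-2-en-1-one | C1=CC(=O)[C@H]([C@@H](O[Si](CC)(CC)CC)CC(C)=C)[C@@]1(C)CC=C
F3 | step 8 | (1S,2S,3R,3aS,4S,8aR)-1,2-epoxy-3-hydroxy-6,8a-dimethyl-3-(propan-2-yl)-1,2,3,3a,4,5,8,8a-octahydroazulen-4-yl 4-[(tert-butyldimethylsilyl)oxy]benzoate | O1[C@@H]2[C@H]1[C@@](O)(C(C)C)[C@@H]3[C@@H](OC(=O)c4ccc(O[Si](C)(C)C(C)(C)C)cc4)CC(C)=CC[C@@]23C
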